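The 2,3-dihydrobenzofuran is traced back to its aromatic benzofuran, whose furan ring is cut at C3–C3a and O1–C2. This exploits two features: O1 sits ortho to C3a on the phloroglucinol-derived ring, and C2 carries a single substituent, Cα, so C2–C3 can come from the C≡C of a terminal alkyne. One palladium/copper operation joins o-iodophenol 9 to alkyne 7 and closes the furan. Precursor 7 is a 3,3-diarylpropyne whose propargylic carbon is Cα, already (R) and bonded to C8 of fully benzylated (+)-catechin; its 3-OH is masked as a benzyl ether. Catalyst-controlled hydrogenation then sets C2.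

Key step: step 6

Assumption: the ligand antipodes written in steps 4 and 7 are those expected to give the required sense; a trial with each antipode is to confirm this, and the mirror-image ligand is used if the sense is reversed.

Remark: Cα keeps one spatial arrangement from 7 to 13. Its CIP label is R in 7, 11, 12 and 13 and S in 10 only because the substituted alkynyl group outranks the catechol ring there.

Step 1
Reactants: 1 3,4-bis(benzyloxy)benzaldehyde
Product: 3 (±)-1-[3,4-bis(benzyloxy)phenyl]prop-2-yn-1-yl acetate, via bromomagnesium propargylic alkoxide 2 (not isolated)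
Conditions: HC≡CMgBr (1.15 equiv), THF, 0 °C; then Ac2O (1.5 equiv), 0 °C → rt
Reagents that add atoms: ethynylmagnesium bromide, C#C[Mg]Br; acetic anhydride, CC(=O)OC(C)=O
Why: Grignard 1,2-addition of the alkynyl reagent to the aldehyde and O-acylation of the alkoxide in the same flask are routine, and the racemate suffices because step 4 is stereoconvergent.

Step 2
Reactants: 4 (+)-catechin, (2R,3S)
Product: 5 5,7,3',4'-tetra-O-benzyl-(+)-catechin, i.e. (2R,3S)-5,7-bis(benzyloxy)-2-[3,4-bis(benzyloxy)phenyl]chroman-3-ol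
Conditions: BnBr (4.4 equiv), K2CO3, DMF, 0 °C → rt, Ar
Reagents that add atoms: benzyl bromide, BrCc1ccccc1
Why: Williamson etherification with a carbonate base alkylates only the four phenols and leaves the secondary alcohol and both stereocentres untouched.

Step 3
Reactants: 5 5,7,3',4'-tetra-O-benzyl-(+)-catechin
Product: 6 3,5,7,3',4'-penta-O-benzyl-(+)-catechin, i.e. (2R,3S)-3,5,7-tris(benzyloxy)-2-[3,4-bis(benzyloxy)phenyl]chromane
Conditions: NaH (1.5 equiv), BnBr (1.3 equiv), Bu4NI (cat.), DMF, 0 °C → rt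
Reagents that add atoms: benzyl bromide, BrCc1ccccc1
Why: Williamson etherification of the secondary alkoxide cannot disturb C2 or C3 once no free phenol remains, and the benzyl ether keeps the 3-OH away from the copper and ruthenium catalysts and is removed in the last step with the others.

Step 4
Reactants: 3 (±)-1-[3,4-bis(benzyloxy)phenyl]prop-2-yn-1-yl acetate; 6 penta-O-benzyl-(+)-catechin
Product: 7 (2R,3S)-3,5,7-tris(benzyloxy)-2-[3,4-bis(benzyloxy)phenyl]-8-{(1R)-1-[3,4-bis(benzyloxy)phenyl]prop-2-yn-1-yl}chromane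
Conditions: Cu(OTf)·½C6H6 (10 mol %), (S,S)-Ph-pybox (12 mol %), iPr2NEt (1.2 equiv), CF3CH2OH/CH2Cl2, −20 °C
Reagents that add atoms: none
Why: Proposed new method: the copper(I)–pybox acetylide of 3 should expel acetate to give a copper allenylidene, a planar γ-electrophile on which both enantiomers of 3 converge, and C8 of 6 (the most nucleophilic A-ring carbon and, unlike C6 between two benzyloxy groups, open on its O1 side) should attack the face left free by the ligand, which sets Cα as (R) under catalyst control before rearomatisation and protodemetalation; the closest known reaction type is the copper-catalysed enantioselective propargylic Friedel–Crafts alkylation of indoles and electron-rich phenols with 1-arylpropargyl esters, extended here to a fully O-alkylated phloroglucinol-type arene, for which weakly nucleophilic trifluoroethanol is chosen so that the solvent does not intercept the electrophile.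

Step 5
Reactants: 8 3,5-bis(benzyloxy)phenol
Product: 9 2-iodo-3,5-bis(benzyloxy)phenol
Conditions: NIS (1.0 equiv), CH2Cl2, −40 → 0 °C, dark
Reagents that add atoms: N-iodosuccinimide, O=C1CCC(=O)N1I
Why: Electrophilic aromatic iodination should favour the two equivalent positions ortho to the hydroxyl, helped by hydrogen-bonded delivery in a non-polar solvent, over C4 between two benzyloxy groups, and any 4-iodo isomer is symmetric and should be separable by chromatography.

Step 6
Reactants: 9 2-iodo-3,5-bis(benzyloxy)phenol (1.2 equiv); 7 the (1R)-3,3-diarylpropyne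
Product: 11 (2R,3S)-3,5,7-tris(benzyloxy)-2-[3,4-bis(benzyloxy)phenyl]-8-{(R)-[4,6-bis(benzyloxy)-1-benzofuran-2-yl][3,4-bis(benzyloxy)phenyl]methyl}chromane, via o-alkynylphenol 10 (not isolated)
Conditions: PdCl2(PPh3)2 (5 mol %), CuI (10 mol %), Et3N (3 equiv), degassed DMF, 25 °C then 55 °C
Reagents that add atoms: none
Why: Oxidative addition of Pd(0) into the C–I bond of 9, transmetalation of the copper acetylide of 7 and reductive elimination form C3–C3a and give o-alkynylphenol 10, whose phenolic oxygen then adds to the metal-activated triple bond and, after protodemetalation, forms O1–C2. The closest known reaction type is the one-pot Sonogashira coupling–cycloisomerisation of o-iodophenols with terminal alkynes to 2-substituted benzofurans. The furan ring closes 5-endo-dig, the only mode open to an oxygen ortho to the alkyne, which places Cα on C2 and the two benzyloxy groups of 9 at C4 and C6. No stereocentre is created. The selectivity needed is retention of the configuration at the doubly benzylic propargylic Cα, that is, no base-induced propargyl-to-allene isomerisation; this is secured by using only a tertiary amine at moderate temperature, by the two electron-rich aryl groups that lower the acidity of the Cα–H bond, and by the fact that Cα is no longer propargylic once the aromatic furan has formed. Chemoselectivity is not in question because 9 holds the only aryl halide and the only free hydroxyl.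

Step 7
Reactants: 11 the 2-(diarylmethyl)-4,6-bis(benzyloxy)benzofuran
Product: 12 (2R,3S)-3,5,7-tris(benzyloxy)-2-[3,4-bis(benzyloxy)phenyl]-8-{(R)-[(2S)-4,6-bis(benzyloxy)-2,3-dihydro-1-benzofuran-2-yl][3,4-bis(benzyloxy)phenyl]methyl}chromane
Conditions: Ru(cod)(2-methylallyl)2 (5 mol %), (R,R)-SINpEt·HBF4 (10 mol %), KOtBu, hexane, 70 °C (precatalyst); then 11, H2 (60 bar), toluene, 25–40 °C
Reagents that add atoms: none
Why: Ruthenium–N-heterocyclic carbene catalysed asymmetric hydrogenation of 2-substituted benzofurans reduces only the furan C2=C3 bond, and the chiral carbene ligands choose the face of the flat heteroarene, so C2 should be set as (S) under catalyst control while the benzyl ethers, the carbocyclic rings and Cα stay untouched.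

Step 8
Reactants: 12 the nona-O-benzyl dihydrobenzofuran
Product: 13 (2R,3S)-2-(3,4-dihydroxyphenyl)-8-{(R)-(3,4-dihydroxyphenyl)[(2S)-4,6-dihydroxy-2,3-dihydro-1-benzofuran-2-yl]methyl}chromane-3,5,7-triol (CNP0280971.2)
Conditions: H2 (1 atm), 20 % Pd(OH)2/C, THF/MeOH (1:1), rt; filtration under Ar
Reagents that add atoms: none
Why: Catalytic hydrogenolysis of the eight aryl benzyl ethers and the one alkyl benzyl ether is the standard last step for benzylated flavan-3-ols and should leave the catechin C2–O1 bond, the dihydrobenzofuran and all four stereocentres intact.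

Compound list

1 | 3,4-bis(benzyloxy)benzaldehyde | O=Cc1ccc(OCc2ccccc2)c(OCc2ccccc2)c1 | starting material
2 | bromomagnesium 1-[3,4-bis(benzyloxy)phenyl]prop-2-yn-1-olate (racemic) | C#CC([O-])c1ccc(OCc2ccccc2)c(OCc2ccccc2)c1.[Mg+2].[Br-] | intermediate
3 | (±)-1-[3,4-bis(benzyloxy)phenyl]prop-2-yn-1-yl acetate | C#CC(OC(C)=O)c1ccc(OCc2ccccc2)c(OCc2ccccc2)c1 | intermediate
4 | (+)-catechin, (2R,3S) | O[C@H]1Cc2c(O)cc(O)cc2O[C@@H]1c1ccc(O)c(O)c1 | starting material
5 | 5,7,3',4'-tetra-O-benzyl-(+)-catechin | O[C@H]1Cc2c(OCc3ccccc3)cc(OCc3ccccc3)cc2O[C@@H]1c1ccc(OCc2ccccc2)c(OCc2ccccc2)c1 | intermediate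
6 | 3,5,7,3',4'-penta-O-benzyl-(+)-catechin | c1ccccc1CO[C@H]1Cc2c(OCc3ccccc3)cc(OCc3ccccc3)cc2O[C@@H]1c1ccc(OCc2ccccc2)c(OCc2ccccc2)c1 | intermediate
7 | (2R,3S)-3,5,7-tris(benzyloxy)-2-[3,4-bis(benzyloxy)phenyl]-8-{(1R)-1-[3,4-bis(benzyloxy)phenyl]prop-2-yn-1-yl}chromane | C#C[C@H](c1ccc(OCc2ccccc2)c(OCc2ccccc2)c1)c1c(OCc2ccccc2)cc(OCc2ccccc2)c2c1O[C@H](c1ccc(OCc3ccccc3)c(OCc3ccccc3)c1)[C@@H](OCc1ccccc1)C2 | intermediate
8 | 3,5-bis(benzyloxy)phenol | Oc1cc(OCc2ccccc2)cc(OCc2ccccc2)c1 | starting material
9 | 2-iodo-3,5-bis(benzyloxy)phenol | Oc1cc(OCc2ccccc2)cc(OCc2ccccc2)c1I | intermediate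
10 | 2-{(3S)-3-[3,4-bis(benzyloxy)phenyl]-3-[(2R,3S)-3,5,7-tris(benzyloxy)-2-[3,4-bis(benzyloxy)phenyl]chroman-8-yl]prop-1-yn-1-yl}-3,5-bis(benzyloxy)phenol | Oc1cc(OCc2ccccc2)cc(OCc2ccccc2)c1C#C[C@H](c1ccc(OCc2ccccc2)c(OCc2ccccc2)c1)c1c(OCc2ccccc2)cc(OCc2ccccc2)c2c1O[C@H](c1ccc(OCc3ccccc3)c(OCc3ccccc3)c1)[C@@H](OCc1ccccc1)C2 | intermediate
11 | (2R,3S)-3,5,7-tris(benzyloxy)-2-[3,4-bis(benzyloxy)phenyl]-8-{(R)-[4,6-bis(benzyloxy)-1-benzofuran-2-yl][3,4-bis(benzyloxy)phenyl]methyl}chromane | O(Cc1ccccc1)c1cc(OCc2ccccc2)c2cc([C@H](c3ccc(OCc4ccccc4)c(OCc4ccccc4)c3)c3c(OCc4ccccc4)cc(OCc4ccccc4)c4c3O[C@H](c3ccc(OCc5ccccc5)c(OCc5ccccc5)c3)[C@@H](OCc3ccccc3)C4)oc2c1 | intermediate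
12 | (2R,3S)-3,5,7-tris(benzyloxy)-2-[3,4-bis(benzyloxy)phenyl]-8-{(R)-[(2S)-4,6-bis(benzyloxy)-2,3-dihydro-1-benzofuran-2-yl][3,4-bis(benzyloxy)phenyl]methyl}chromane | O(Cc1ccccc1)c1cc(OCc2ccccc2)c2c(c1)O[C@H]([C@H](c1ccc(OCc3ccccc3)c(OCc3ccccc3)c1)c1c(OCc3ccccc3)cc(OCc3ccccc3)c3c1O[C@H](c1ccc(OCc4ccccc4)c(OCc4ccccc4)c1)[C@@H](OCc1ccccc1)C3)C2 | intermediate
13 | (2R,3S)-2-(3,4-dihydroxyphenyl)-8-{(R)-(3,4-dihydroxyphenyl)[(2S)-4,6-dihydroxy-2,3-dihydro-1-benzofuran-2-yl]methyl}chromane-3,5,7-triol | Oc1cc(O)c2c(c1)O[C@H]([C@H](c1ccc(O)c(O)c1)c1c(O)cc(O)c3c1O[C@H](c1ccc(O)c(O)c1)[C@@H](O)C3)C2 | target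

Total step count: 8. Longest linear sequence: 6 steps (steps 2, 3, 4, 6, 7 and 8, from (+)-catechin).

Steps most likely to fail

Step 4. The fully O-alkylated A ring may be too weak a nucleophile for the copper allenylidene, so the electrophile could be lost to solvent capture or oligomerisation. Face selectivity could also be poor if the chiral flavan and the ligand are mismatched, and some attack at C6 is possible. The fallback uses known chemistry and sets out from 3 and 6. Acid-catalysed SN1 propargylic Friedel–Crafts alkylation (catalytic BF3·OEt2, CH2Cl2, −40 °C, conditions under which benzylated flavans are routinely C8-alkylated) should give 7 together with its Cα epimer, (2R,3S)-3,5,7-tris(benzyloxy)-2-[3,4-bis(benzyloxy)phenyl]-8-{(1S)-1-[3,4-bis(benzyloxy)phenyl]prop-2-yn-1-yl}chromane F1. The two are diastereomers and are to be separated by chromatography; the route is rejoined at 7.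

Step 6. Oxidative addition into the electron-rich aryl iodide flanked by two oxygen substituents may be slow, which would let alkyne homocoupling compete. Long warming with amine could erode Cα through propargyl-to-allene isomerisation, and ring closure could stall at the alkynylphenol. The fallback separates coupling from cyclisation and sets out from 9. Acetylation (Ac2O, pyridine) gives 2-iodo-3,5-bis(benzyloxy)phenyl acetate F2, a better partner for oxidative addition that cannot cyclise. Sonogashira coupling with 7 at room temperature (PdCl2(PPh3)2, CuI, Et3N, THF) gives the alkynylaryl acetate, 2-{(3S)-3-[3,4-bis(benzyloxy)phenyl]-3-[(2R,3S)-3,5,7-tris(benzyloxy)-2-[3,4-bis(benzyloxy)phenyl]chroman-8-yl]prop-1-yn-1-yl}-3,5-bis(benzyloxy)phenyl acetate F3. Mild hydrazinolysis (N2H4·H2O, THF, 0 °C) frees phenol 10, now isolated, and base-free π-acid catalysis (Ph3PAuNTf2, toluene, rt) closes the furan 5-endo-dig, rejoining the route at 11.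

Step 7. The very bulky diarylmethyl group at C2 may slow turnover, and the existing Cα centre may be mismatched with the catalyst, giving poor facial selectivity. The fallback gives up catalyst control and sets out from 11. Heterogeneous hydrogenation (H2, 30 bar, Pd(OH)2/C, THF/MeOH/AcOH) should reduce the furan C2=C3 bond and cleave all benzyl ethers in one operation. It should give 13 together with its C2 epimer, (2R,3S)-2-(3,4-dihydroxyphenyl)-8-{(R)-(3,4-dihydroxyphenyl)[(2R)-4,6-dihydroxy-2,3-dihydro-1-benzofuran-2-yl]methyl}chromane-3,5,7-triol F4. The two free polyphenols are to be separated by reversed-phase HPLC, so the route is rejoined at 13 and step 8 is not needed.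

Further compounds

F1 | step 4 | (2R,3S)-3,5,7-tris(benzyloxy)-2-[3,4-bis(benzyloxy)phenyl]-8-{(1S)-1-[3,4-bis(benzyloxy)phenyl]prop-2-yn-1-yl}chromane | C#C[C@@H](c1ccc(OCc2ccccc2)c(OCc2ccccc2)c1)c1c(OCc2ccccc2)cc(OCc2ccccc2)c2c1O[C@H](c1ccc(OCc3ccccc3)c(OCc3ccccc3)c1)[C@@H](OCc1ccccc1)C2
F2 | step 6 | 2-iodo-3,5-bis(benzyloxy)phenyl acetate | CC(=O)Oc1cc(OCc2ccccc2)cc(OCc2ccccc2)c1I
F3 | step 6 | 2-{(3S)-3-[3,4-bis(benzyloxy)phenyl]-3-[(2R,3S)-3,5,7-tris(benzyloxy)-2-[3,4-bis(benzyloxy)phenyl]chroman-8-yl]prop-1-yn-1-yl}-3,5-bis(benzyloxy)phenyl acetate | CC(=O)Oc1cc(OCc2ccccc2)cc(OCc2ccccc2)c1C#C[C@H](c1ccc(OCc2ccccc2)c(OCc2ccccc2)c1)c1c(OCc2ccccc2)cc(OCc2ccccc2)c2c1O[C@H](c1ccc(OCc3ccccc3)c(OCc3ccccc3)c1)[C@@H](OCc1ccccc1)C2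
F4 | step 7 | (2R,3S)-2-(3,4-dihydroxyphenyl)-8-{(R)-(3,4-dihydroxyphenyl)[(2R)-4,6-dihydroxy-2,3-dihydro-1-benzofuran-2-yl]methyl}chromane-3,5,7-triol | Oc1cc(O)c2c(c1)O[C@@H]([C@H](c1ccc(O)c(O)c1)c1c(O)cc(O)c3c1O[C@H](c1ccc(O)c(O)c1)[C@@H](O)C3)C2
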